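**Plan**

- Retrosynthesis: the epoxyquinol is taken back to a p-methoxyphenol (dearomatization to the quinone monoketal, epoxidation, ketal hydrolysis, reduction) and the C8 methylene to a C8 ketone. Ring A is then cut at C3–C4 and C1–C10, leaving a ring B diene and a three-carbon C1–C3 unit.
- Enabling feature: in ring A the two methyl-bearing quaternary carbons C4 and C10 stand 1,3 to each other across the C5 methine. Each is therefore the internal carbon of a 1,1-disubstituted alkene (isopropenyl on C5, methylene at C10), and hydrogen-atom transfer turns both into tertiary radicals that 2,3-bis(phenylsulfonyl)propene can bridge.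
- Forward order: aryl fragment (steps 1–4); acyclic chain and ring B (steps 5–12); ring A by the radical annulation (step 13); C8 methylene and arene-to-epoxyquinol sequence (steps 14–23).
- Stereochemistry: C8–O from (S)-BINAP hydrogenation (a relay centre, destroyed later); C9 from anti alkylation; C5 from the chair ene transition state; C10 in the key step, anti to the axial C8 silyloxy group; epoxide face from a cinchona phase-transfer catalyst; C5′ carbinol from epoxide-directed hydride delivery.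

Key step: step 13

Remarks:
- Locants C1–C12 follow drimane numbering (C11 = benzylic CH2, C12 = exocyclic CH2). Primed locants C1′–C6′ denote the oxygenated six-membered ring (C1′ bears C11, C2′ becomes the ketone, C5′ the carbinol). Ar = 4-bromo-5-methoxy-2-(methoxymethoxy)phenyl.
- Assumption: the face-directing sense of the cinchonidinium catalyst in step 21 (and of the (2S,4S)-diol auxiliary in its fallback) is taken as written; if it proves opposite, the pseudoenantiomeric cinchoninium salt or the (2R,4R)-diol is used.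

**Step 1**
Reactants: 1 4-bromo-2,5-dimethoxybenzaldehyde
Product: 2 4-bromo-2-hydroxy-5-methoxybenzaldehyde
Conditions: BCl3, CH2Cl2, 0 °C to 23 °C; aqueous work-up
Reagents that add atoms: none
Why: Chelation-controlled aryl methyl ether cleavage, in which BCl3 bound to the aldehyde oxygen should remove only the ortho methyl group.

**Step 2**
Reactants: 2 4-bromo-2-hydroxy-5-methoxybenzaldehyde
Product: 3 4-bromo-5-methoxy-2-(methoxymethoxy)benzaldehyde
Conditions: MOMCl, i-Pr2NEt, CH2Cl2, 0 °C to 23 °C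
Reagents that add atoms: chloromethyl methyl ether COCCl
Why: O-Alkylation of the phenol (Williamson type) should give an acetal that survives the later bases, hydrides, Lewis acid and radical conditions.

**Step 3**
Reactants: 3 4-bromo-5-methoxy-2-(methoxymethoxy)benzaldehyde
Product: 4 [4-bromo-5-methoxy-2-(methoxymethoxy)phenyl]methanol
Conditions: NaBH4, MeOH, 0 °C
Reagents that add atoms: none
Why: Borohydride reduction of an aryl aldehyde should proceed without touching the aryl bromide or the acetal.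

**Step 4**
Reactants: 4 [4-bromo-5-methoxy-2-(methoxymethoxy)phenyl]methanol
Product: 5 1-bromo-4-(bromomethyl)-2-methoxy-5-(methoxymethoxy)benzene
Conditions: CBr4, PPh3, CH2Cl2, 0 °C
Reagents that add atoms: carbon tetrabromide BrC(Br)(Br)Br
Why: The Appel reaction should convert the benzylic alcohol into the bromide under neutral conditions that leave the MOM acetal intact.

**Step 5**
Reactants: 6 ethyl acetoacetate; 7 prenyl bromide (1-bromo-3-methylbut-2-ene)
Product: 8 ethyl 7-methyl-3-oxooct-6-enoate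
Conditions: LiN(i-Pr)2 (2.1 equiv), THF, 0 °C; then 7, 0 °C
Reagents that add atoms: none
Why: Weiler dianion alkylation, in which the more nucleophilic γ-carbon of the acetoacetate dianion should take the allylic bromide.

**Step 6**
Reactants: 8 ethyl 7-methyl-3-oxooct-6-enoate
Product: 9 ethyl (3S)-3-hydroxy-7-methyloct-6-enoate
Conditions: H2 (50 atm), RuCl2[(S)-BINAP] (0.5 mol%; BINAP = 2,2′-bis(diphenylphosphino)-1,1′-binaphthyl), EtOH, 50 °C
Reagents that add atoms: none
Why: Noyori asymmetric hydrogenation of a β-keto ester, in which the (S)-ligand should deliver the (S)-carbinol (future C8) and leave the trisubstituted alkene alone.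

**Step 7**
Reactants: 9 ethyl (3S)-3-hydroxy-7-methyloct-6-enoate; 5 1-bromo-4-(bromomethyl)-2-methoxy-5-(methoxymethoxy)benzene
Product: 10 ethyl (2S,3S)-2-(ArCH2)-3-hydroxy-7-methyloct-6-enoate
Conditions: LiN(i-Pr)2 (2.05 equiv), THF, −78 °C to −20 °C; then 5, DMPU, −78 °C to −10 °C
Reagents that add atoms: none
Why: Fráter–Seebach alkylation, in which the chelated alkoxide–enolate dianion should be benzylated anti to the C3 side chain, setting C9 as the 2,3-anti isomer.

**Step 8**
Reactants: 10 ethyl (2S,3S)-2-(ArCH2)-3-hydroxy-7-methyloct-6-enoate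
Product: 11 ethyl (2S,3S)-2-(ArCH2)-3-[(tert-butyldimethylsilyl)oxy]-7-methyloct-6-enoate
Conditions: TBSOTf, 2,6-lutidine, CH2Cl2, −78 °C
Reagents that add atoms: tert-butyldimethylsilyl triflate CC(C)(C)[Si](C)(C)OS(=O)(=O)C(F)(F)F
Why: Silylation of the secondary alcohol should install the bulky C8 group that later shields the β face of ring B.

**Step 9**
Reactants: 11 ethyl (2S,3S)-2-(ArCH2)-3-[(tert-butyldimethylsilyl)oxy]-7-methyloct-6-enoate
Product: 12 (2S,3S)-2-(ArCH2)-3-[(tert-butyldimethylsilyl)oxy]-7-methyloct-6-enal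
Conditions: i-Bu2AlH (1.1 equiv), CH2Cl2, −78 °C; Rochelle salt work-up; used at once
Reagents that add atoms: none
Why: Partial reduction of the ester should stop at the aldehyde because the aluminium hemiacetal is stable at −78 °C.

**Step 10**
Reactants: 12 (2S,3S)-2-(ArCH2)-3-[(tert-butyldimethylsilyl)oxy]-7-methyloct-6-enal
Product: 13 (1S,2R,3S,6S)-2-(ArCH2)-3-[(tert-butyldimethylsilyl)oxy]-6-(prop-1-en-2-yl)cyclohexan-1-ol
Conditions: Me2AlCl (1.2 equiv), CH2Cl2, −78 °C
Reagents that add atoms: none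
Why: Intramolecular carbonyl-ene cyclization of the citronellal-to-isopulegol type should close ring B (C5–C10) through a chair transition state with the arylmethyl group equatorial and the silyloxy group axial, so that the new isopropenyl group at C5 is equatorial and cis to the C9 substituent.

**Step 11**
Reactants: 13 (1S,2R,3S,6S)-2-(ArCH2)-3-[(tert-butyldimethylsilyl)oxy]-6-(prop-1-en-2-yl)cyclohexan-1-ol
Product: 14 (2S,3S,6S)-2-(ArCH2)-3-[(tert-butyldimethylsilyl)oxy]-6-(prop-1-en-2-yl)cyclohexan-1-one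
Conditions: Dess–Martin periodinane, NaHCO3, CH2Cl2, 0 °C
Reagents that add atoms: none
Why: Buffered Dess–Martin oxidation should give the ketone without epimerizing C5 or C9 and without moving the β,γ-alkene into conjugation.

**Step 12**
Reactants: 14 (2S,3S,6S)-2-(ArCH2)-3-[(tert-butyldimethylsilyl)oxy]-6-(prop-1-en-2-yl)cyclohexan-1-one
Product: 15 tert-butyl{[(1S,2R,4S)-2-(ArCH2)-3-methylidene-4-(prop-1-en-2-yl)cyclohexyl]oxy}dimethylsilane
Conditions: Cp2Ti(CH3)2 (3 equiv), toluene/THF, 70 °C, dark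
Reagents that add atoms: dimethyltitanocene (Petasis reagent) C[Ti](C)(C1C=CC=C1)C1C=CC=C1
Why: Petasis methylenation, a non-basic titanium carbene olefination, should convert the hindered enolizable ketone into the C10 methylene without epimerization.

**Step 13**
Reactants: 15 tert-butyl{[(1S,2R,4S)-2-(ArCH2)-3-methylidene-4-(prop-1-en-2-yl)cyclohexyl]oxy}dimethylsilane; 16 2,3-bis(phenylsulfonyl)prop-1-ene
Product: 18 tert-butyl{[(1R,2S,4aS,8aS)-1-(ArCH2)-5,5,8a-trimethyl-7-(phenylsulfonyl)decahydronaphthalen-2-yl]oxy}dimethylsilane (C7 epimers), via C4-allylated vinyl sulfone 17 (not isolated)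
Conditions: 16 (1.3 equiv), Fe(acac)3 (0.5 equiv), PhSiH3 (4 equiv, slow addition), EtOH/ethylene glycol 5:1, 0.02 M, 60 °C
Reagents that add atoms: none
Why: Proposed new method: hydrogen-atom transfer from the iron hydride formed from Fe(acac)3 and PhSiH3 to the less hindered isopropenyl group of 15 should give the tertiary C4 radical, which adds to the CH2 terminus of 16 and expels a phenylsulfonyl radical to give vinyl sulfone 17; a second hydrogen-atom transfer to the C10 methylene then gives the tertiary C10 radical, which closes ring A onto the free terminus of the 2-sulfonylalkene, and the α-sulfonyl radical is reduced by ferrous iron and protonated. The closest known reactions are the iron-mediated reductive coupling of 1,1-disubstituted alkenes with vinyl sulfones (also in its intramolecular form) and radical allylation by addition–fragmentation of 2-substituted allyl sulfones; joining them into a two-bond annulation of a skipped diene is the new element. Ring A closes in the 6-endo-trig mode, preferred over 5-exo because the sulfonyl group on C2 polarizes the alkene so that the nucleophilic radical attacks C1 and a stabilized radical results. C10 is the only lasting new stereocentre (C2 forms as a mixture and its sulfone is removed in step 19): the axial silyloxy group on C8 is 1,3-diaxial to the β lobe of the C10 radical, so C1 should bond on the α face through a chair–chair transition state, leaving the methyl group β and trans to H5. The step needs one annulation per molecule and no alkene migration; the near-stoichiometric amount of 16, slow silane addition, high dilution and the fast intramolecular second addition should secure the first, and the iron hydride (which isomerizes alkenes far less than cobalt hydrides) the second.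

**Step 14**
Reactants: 18 tert-butyl{[(1R,2S,4aS,8aS)-1-(ArCH2)-5,5,8a-trimethyl-7-(phenylsulfonyl)decahydronaphthalen-2-yl]oxy}dimethylsilane
Product: 19 (1R,2S,4aS,8aS)-1-(ArCH2)-5,5,8a-trimethyl-7-(phenylsulfonyl)decahydronaphthalen-2-ol
Conditions: HF·pyridine, THF/pyridine, 0 °C to 23 °C
Reagents that add atoms: none
Why: Fluoride desilylation should remove the strained axial silyl ether and leave the aryl MOM acetal untouched.

**Step 15**
Reactants: 19 (1R,2S,4aS,8aS)-1-(ArCH2)-5,5,8a-trimethyl-7-(phenylsulfonyl)decahydronaphthalen-2-ol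
Product: 20 (1R,4aS,8aS)-1-(ArCH2)-5,5,8a-trimethyl-7-(phenylsulfonyl)octahydronaphthalen-2(1H)-one
Conditions: Dess–Martin periodinane, NaHCO3, CH2Cl2, 23 °C
Reagents that add atoms: none
Why: Dess–Martin oxidation should give the C8 ketone, in which C9 already holds the thermodynamically preferred equatorial arylmethyl group.

**Step 16**
Reactants: 20 (1R,4aS,8aS)-1-(ArCH2)-5,5,8a-trimethyl-7-(phenylsulfonyl)octahydronaphthalen-2(1H)-one
Product: 21 1-bromo-2-methoxy-5-(methoxymethoxy)-4-{[(1S,4aS,8aS)-5,5,8a-trimethyl-2-methylidene-7-(phenylsulfonyl)decahydronaphthalen-1-yl]methyl}benzene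
Conditions: Ph3PCH3Br, KOt-Bu, toluene, 80 °C
Reagents that add atoms: methyltriphenylphosphonium bromide C[P+](c1ccccc1)(c1ccccc1)c1ccccc1.[Br-]
Why: Wittig methylenation, as used on 8-oxodrimanes, should install the exocyclic C8=C12 alkene, and any base-induced equilibration at C9 favours the required equatorial isomer.

**Step 17**
Reactants: 21 1-bromo-2-methoxy-5-(methoxymethoxy)-4-{[(1S,4aS,8aS)-5,5,8a-trimethyl-2-methylidene-7-(phenylsulfonyl)decahydronaphthalen-1-yl]methyl}benzene
Product: 22 5-bromo-4-methoxy-2-{[(1S,4aS,8aS)-5,5,8a-trimethyl-2-methylidene-7-(phenylsulfonyl)decahydronaphthalen-1-yl]methyl}phenol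
Conditions: ZnBr2 (1 equiv), n-PrSH (2 equiv), CH2Cl2, 0 °C, 10 min
Reagents that add atoms: none
Why: Lewis acid-promoted acetal exchange of the phenolic MOM ether with the thiol should free the phenol under conditions too mild to isomerize the exocyclic alkene.

**Step 18**
Reactants: 22 5-bromo-4-methoxy-2-{[(1S,4aS,8aS)-5,5,8a-trimethyl-2-methylidene-7-(phenylsulfonyl)decahydronaphthalen-1-yl]methyl}phenol
Product: 23 5-(hydroxymethyl)-4-methoxy-2-{[(1S,4aS,8aS)-5,5,8a-trimethyl-2-methylidene-7-(phenylsulfonyl)decahydronaphthalen-1-yl]methyl}phenol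
Conditions: potassium acetoxymethyltrifluoroborate (1.5 equiv), Pd(dba)2 (5 mol%), 2-dicyclohexylphosphino-2′,6′-diisopropoxybiphenyl (10 mol%), Na2CO3 (3 equiv), dioxane/H2O 10:1, 85 °C, degassed
Reagents that add atoms: potassium acetoxymethyltrifluoroborate CC(=O)OC[B-](F)(F)F.[K+]
Why: Suzuki–Miyaura coupling of the aryl bromide with the acetoxymethyltrifluoroborate, whose acetate is hydrolysed in the basic medium, should give the hydroxymethyl arene directly.

**Step 19**
Reactants: 23 5-(hydroxymethyl)-4-methoxy-2-{[(1S,4aS,8aS)-5,5,8a-trimethyl-2-methylidene-7-(phenylsulfonyl)decahydronaphthalen-1-yl]methyl}phenol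
Product: 24 5-(hydroxymethyl)-4-methoxy-2-{[(1S,4aS,8aS)-5,5,8a-trimethyl-2-methylidenedecahydronaphthalen-1-yl]methyl}phenol
Conditions: Mg turnings, MeOH, 50 °C
Reagents that add atoms: none
Why: Reductive desulfonylation by electron transfer from magnesium should replace the C2 sulfonyl group by hydrogen now that no aryl halide remains.

**Step 20**
Reactants: 24 5-(hydroxymethyl)-4-methoxy-2-{[(1S,4aS,8aS)-5,5,8a-trimethyl-2-methylidenedecahydronaphthalen-1-yl]methyl}phenol
Product: 25 5-(hydroxymethyl)-4,4-dimethoxy-2-{[(1S,4aS,8aS)-5,5,8a-trimethyl-2-methylidenedecahydronaphthalen-1-yl]methyl}cyclohexa-2,5-dien-1-one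
Conditions: PhI(OAc)2 (1.1 equiv), MeOH, 0 °C
Reagents that add atoms: methanol CO
Why: Oxidative dearomatization of the p-methoxyphenol in methanol should give the quinone monoketal with the ketone at C2′, next to the carbon that bears C11.

**Step 21**
Reactants: 25 5-(hydroxymethyl)-4,4-dimethoxy-2-{[(1S,4aS,8aS)-5,5,8a-trimethyl-2-methylidenedecahydronaphthalen-1-yl]methyl}cyclohexa-2,5-dien-1-one
Product: 26 (1S,6R)-4-(hydroxymethyl)-5,5-dimethoxy-1-{[(1S,4aS,8aS)-5,5,8a-trimethyl-2-methylidenedecahydronaphthalen-1-yl]methyl}-7-oxabicyclo[4.1.0]hept-3-en-2-one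
Conditions: t-BuOOH, N-benzylcinchonidinium chloride (10 mol%), aq. NaOH, toluene, 0 °C
Reagents that add atoms: tert-butyl hydroperoxide CC(C)(C)OO
Why: Weitz–Scheffer nucleophilic epoxidation under chiral phase-transfer catalysis (Wynberg type) should take place at the C1′=C6′ enone, whose β-carbon is unsubstituted while that of the other enone carries the hydroxymethyl group, with the catalyst choosing the face that sets C1′ and C6′.

**Step 22**
Reactants: 26 (1S,6R)-4-(hydroxymethyl)-5,5-dimethoxy-1-{[(1S,4aS,8aS)-5,5,8a-trimethyl-2-methylidenedecahydronaphthalen-1-yl]methyl}-7-oxabicyclo[4.1.0]hept-3-en-2-one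
Product: 27 (1S,6R)-4-(hydroxymethyl)-1-{[(1S,4aS,8aS)-5,5,8a-trimethyl-2-methylidenedecahydronaphthalen-1-yl]methyl}-7-oxabicyclo[4.1.0]hept-3-ene-2,5-dione
Conditions: aq. HF, MeCN, 0 °C
Reagents that add atoms: water O
Why: Mild acid hydrolysis of the dimethyl ketal should unveil the C5′ carbonyl without opening the epoxide or moving the exocyclic alkene.

**Step 23**
Reactants: 27 (1S,6R)-4-(hydroxymethyl)-1-{[(1S,4aS,8aS)-5,5,8a-trimethyl-2-methylidenedecahydronaphthalen-1-yl]methyl}-7-oxabicyclo[4.1.0]hept-3-ene-2,5-dione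
Product: 28 (1S,5R,6S)-5-hydroxy-4-(hydroxymethyl)-1-{[(1S,4aS,8aS)-5,5,8a-trimethyl-2-methylidenedecahydronaphthalen-1-yl]methyl}-7-oxabicyclo[4.1.0]hept-3-en-2-one
Conditions: i-Bu2AlH (3 equiv), THF, −78 °C
Reagents that add atoms: none
Why: 1,2-Reduction with i-Bu2AlH should take the C5′ carbonyl (C2′ is shielded by the quaternary C1′ and its drimanylmethyl group, and the neighbouring aluminium alkoxide activates C5′), with aluminium bound to the epoxide oxygen delivering hydride on the epoxide face to give the trans epoxy alcohol.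

**Compound list**

1 | 4-bromo-2,5-dimethoxybenzaldehyde | COc1cc(Br)c(OC)cc1C=O | starting material
2 | 4-bromo-2-hydroxy-5-methoxybenzaldehyde | COc1cc(C=O)c(O)cc1Br | intermediate
3 | 4-bromo-5-methoxy-2-(methoxymethoxy)benzaldehyde | COCOc1cc(Br)c(OC)cc1C=O | intermediate
4 | [4-bromo-5-methoxy-2-(methoxymethoxy)phenyl]methanol | COCOc1cc(Br)c(OC)cc1CO | intermediate
5 | 1-bromo-4-(bromomethyl)-2-methoxy-5-(methoxymethoxy)benzene | COCOc1cc(Br)c(OC)cc1CBr | intermediate
6 | ethyl acetoacetate | CCOC(=O)CC(C)=O | starting material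
7 | prenyl bromide (1-bromo-3-methylbut-2-ene) | CC(C)=CCBr | starting material
8 | ethyl 7-methyl-3-oxooct-6-enoate | CCOC(=O)CC(=O)CCC=C(C)C | intermediate
9 | ethyl (3S)-3-hydroxy-7-methyloct-6-enoate | CCOC(=O)C[C@@H](O)CCC=C(C)C | intermediate
10 | ethyl (2S,3S)-2-{[4-bromo-5-methoxy-2-(methoxymethoxy)phenyl]methyl}-3-hydroxy-7-methyloct-6-enoate | CC(C)=CCC[C@H](O)[C@@H](C(=O)OCC)Cc1cc(OC)c(Br)cc1OCOC | intermediate
11 | ethyl (2S,3S)-2-{[4-bromo-5-methoxy-2-(methoxymethoxy)phenyl]methyl}-3-[(tert-butyldimethylsilyl)oxy]-7-methyloct-6-enoate | CC(C)=CCC[C@H](O[Si](C)(C)C(C)(C)C)[C@@H](C(=O)OCC)Cc1cc(OC)c(Br)cc1OCOC | intermediate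
12 | (2S,3S)-2-{[4-bromo-5-methoxy-2-(methoxymethoxy)phenyl]methyl}-3-[(tert-butyldimethylsilyl)oxy]-7-methyloct-6-enal | CC(C)=CCC[C@H](O[Si](C)(C)C(C)(C)C)[C@@H](C=O)Cc1cc(OC)c(Br)cc1OCOC | intermediate
13 | (1S,2R,3S,6S)-2-{[4-bromo-5-methoxy-2-(methoxymethoxy)phenyl]methyl}-3-[(tert-butyldimethylsilyl)oxy]-6-(prop-1-en-2-yl)cyclohexan-1-ol | O[C@H]1[C@H](C(C)=C)CC[C@H](O[Si](C)(C)C(C)(C)C)[C@@H]1Cc1cc(OC)c(Br)cc1OCOC | intermediate
14 | (2S,3S,6S)-2-{[4-bromo-5-methoxy-2-(methoxymethoxy)phenyl]methyl}-3-[(tert-butyldimethylsilyl)oxy]-6-(prop-1-en-2-yl)cyclohexan-1-one | O=C1[C@H](C(C)=C)CC[C@H](O[Si](C)(C)C(C)(C)C)[C@@H]1Cc1cc(OC)c(Br)cc1OCOC | intermediate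
15 | tert-butyl{[(1S,2R,4S)-2-{[4-bromo-5-methoxy-2-(methoxymethoxy)phenyl]methyl}-3-methylidene-4-(prop-1-en-2-yl)cyclohexyl]oxy}dimethylsilane | C=C1[C@H](C(C)=C)CC[C@H](O[Si](C)(C)C(C)(C)C)[C@@H]1Cc1cc(OC)c(Br)cc1OCOC | intermediate
16 | 2,3-bis(phenylsulfonyl)prop-1-ene | C=C(CS(=O)(=O)c1ccccc1)S(=O)(=O)c1ccccc1 | starting material
17 | tert-butyl{[(1S,2R,4S)-2-{[4-bromo-5-methoxy-2-(methoxymethoxy)phenyl]methyl}-3-methylidene-4-[2-methyl-4-(phenylsulfonyl)pent-4-en-2-yl]cyclohexyl]oxy}dimethylsilane (not isolated) | C=C1[C@H](C(C)(C)CC(=C)S(=O)(=O)c2ccccc2)CC[C@H](O[Si](C)(C)C(C)(C)C)[C@@H]1Cc1cc(OC)c(Br)cc1OCOC | intermediate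
18 | tert-butyl{[(1R,2S,4aS,8aS)-1-{[4-bromo-5-methoxy-2-(methoxymethoxy)phenyl]methyl}-5,5,8a-trimethyl-7-(phenylsulfonyl)decahydronaphthalen-2-yl]oxy}dimethylsilane (C7 epimers) | CC(C)(C)[Si](C)(C)O[C@H]1CC[C@H]2C(C)(C)CC(S(=O)(=O)c3ccccc3)C[C@]2(C)[C@H]1Cc1cc(OC)c(Br)cc1OCOC | intermediate
19 | (1R,2S,4aS,8aS)-1-{[4-bromo-5-methoxy-2-(methoxymethoxy)phenyl]methyl}-5,5,8a-trimethyl-7-(phenylsulfonyl)decahydronaphthalen-2-ol | O[C@H]1CC[C@H]2C(C)(C)CC(S(=O)(=O)c3ccccc3)C[C@]2(C)[C@H]1Cc1cc(OC)c(Br)cc1OCOC | intermediate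
20 | (1R,4aS,8aS)-1-{[4-bromo-5-methoxy-2-(methoxymethoxy)phenyl]methyl}-5,5,8a-trimethyl-7-(phenylsulfonyl)octahydronaphthalen-2(1H)-one | O=C1CC[C@H]2C(C)(C)CC(S(=O)(=O)c3ccccc3)C[C@]2(C)[C@H]1Cc1cc(OC)c(Br)cc1OCOC | intermediate
21 | 1-bromo-2-methoxy-5-(methoxymethoxy)-4-{[(1S,4aS,8aS)-5,5,8a-trimethyl-2-methylidene-7-(phenylsulfonyl)decahydronaphthalen-1-yl]methyl}benzene | C=C1CC[C@H]2C(C)(C)CC(S(=O)(=O)c3ccccc3)C[C@]2(C)[C@H]1Cc1cc(OC)c(Br)cc1OCOC | intermediate
22 | 5-bromo-4-methoxy-2-{[(1S,4aS,8aS)-5,5,8a-trimethyl-2-methylidene-7-(phenylsulfonyl)decahydronaphthalen-1-yl]methyl}phenol | C=C1CC[C@H]2C(C)(C)CC(S(=O)(=O)c3ccccc3)C[C@]2(C)[C@H]1Cc1cc(OC)c(Br)cc1O | intermediate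
23 | 5-(hydroxymethyl)-4-methoxy-2-{[(1S,4aS,8aS)-5,5,8a-trimethyl-2-methylidene-7-(phenylsulfonyl)decahydronaphthalen-1-yl]methyl}phenol | C=C1CC[C@H]2C(C)(C)CC(S(=O)(=O)c3ccccc3)C[C@]2(C)[C@H]1Cc1cc(OC)c(CO)cc1O | intermediate
24 | 5-(hydroxymethyl)-4-methoxy-2-{[(1S,4aS,8aS)-5,5,8a-trimethyl-2-methylidenedecahydronaphthalen-1-yl]methyl}phenol | C=C1CC[C@H]2C(C)(C)CCC[C@]2(C)[C@H]1Cc1cc(OC)c(CO)cc1O | intermediate
25 | 5-(hydroxymethyl)-4,4-dimethoxy-2-{[(1S,4aS,8aS)-5,5,8a-trimethyl-2-methylidenedecahydronaphthalen-1-yl]methyl}cyclohexa-2,5-dien-1-one | C=C1CC[C@H]2C(C)(C)CCC[C@]2(C)[C@H]1CC1=CC(OC)(OC)C(CO)=CC1=O | intermediate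
26 | (1S,6R)-4-(hydroxymethyl)-5,5-dimethoxy-1-{[(1S,4aS,8aS)-5,5,8a-trimethyl-2-methylidenedecahydronaphthalen-1-yl]methyl}-7-oxabicyclo[4.1.0]hept-3-en-2-one | C=C1CC[C@H]2C(C)(C)CCC[C@]2(C)[C@H]1C[C@]12O[C@H]1C(OC)(OC)C(CO)=CC2=O | intermediate
27 | (1S,6R)-4-(hydroxymethyl)-1-{[(1S,4aS,8aS)-5,5,8a-trimethyl-2-methylidenedecahydronaphthalen-1-yl]methyl}-7-oxabicyclo[4.1.0]hept-3-ene-2,5-dione | C=C1CC[C@H]2C(C)(C)CCC[C@]2(C)[C@H]1C[C@]12O[C@H]1C(=O)C(CO)=CC2=O | intermediate
28 | (1S,5R,6S)-5-hydroxy-4-(hydroxymethyl)-1-{[(1S,4aS,8aS)-5,5,8a-trimethyl-2-methylidenedecahydronaphthalen-1-yl]methyl}-7-oxabicyclo[4.1.0]hept-3-en-2-one | C=C1CC[C@H]2C(C)(C)CCC[C@]2(C)[C@H]1C[C@]12O[C@H]1[C@H](O)C(CO)=CC2=O | target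

**Step count and risks**

Total steps: 23. Longest linear sequence: 21 (steps 1–4 and then 7–23, from 4-bromo-2,5-dimethoxybenzaldehyde 1). The branch from ethyl acetoacetate (steps 5–6) joins at step 7 and runs 19 steps to the target.

Steps most likely to fail:

1. Step 13. The two hydrogen-atom transfers may not run in the needed order and rate. The first tertiary radical can be reduced or can shift the skipped diene into conjugation before it is trapped, and a second molecule of 16 can intercept the C10 radical before ring closure. Fallback, from 14 back to 18, generates the C10 radical without a metal hydride so that only one hydrogen-atom transfer remains. Addition of CH3MgBr/CeCl3 to ketone 14 should give the tertiary alcohol (C10 methyl carbinol) F1. Acylation with methyl chlorooxoacetate (Et3N, DMAP) gives the methyl oxalate F2, and CsOH in aqueous THF gives the cesium oxalate F3. Visible-light photoredox decarboxylation (Ir[dF(CF3)ppy]2(dtbbpy)PF6, blue light, DME/DMF/H2O) in the presence of 16 forms the C1–C10 bond by radical addition and β-sulfonyl elimination, on the face anti to the axial silyloxy group, to give the C10-allylated vinyl sulfone F4. A single intramolecular iron-hydride coupling of the isopropenyl group with the tethered vinyl sulfone (Fe(acac)3, PhSiH3, EtOH, 60 °C; 6-endo) then forms C3–C4 and returns to 18.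

2. Step 21. The peroxide may add with poor facial selectivity, because the catalyst has to override the bias of the neighbouring chiral decalin, or may attack the other enone. Fallback, from 25 back to 27, replaces catalyst control by a covalent auxiliary. Ketal exchange of 25 with (2S,4S)-pentane-2,4-diol (pyridinium p-toluenesulfonate, benzene, 40 °C) should give the C2-symmetric dioxane monoketal F5. Its diastereotopic enone faces are differentiated by the axial methyl group of the dioxane, so epoxidation with t-BuOOH and DBU should give the epoxy ketal F6. Hydrolysis with aq. HF in MeCN releases the diol and returns to 27.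

3. Step 23. Hydride may be delivered on the face opposite to the epoxide, giving the cis epoxy alcohol, or to the C2′ carbonyl. Fallback, from 27 back to 28, accepts the sterically controlled outcome and inverts it. Luche reduction of 27 (NaBH4, CeCl3, MeOH, −78 °C), which attacks anti to the epoxide, should give the cis epoxy alcohol (C5′ epimer of 28) F7. Selective silylation of the primary alcohol (TBSCl, imidazole) gives F8. Mitsunobu inversion with 4-nitrobenzoic acid (PPh3, diisopropyl azodicarboxylate) gives the inverted 4-nitrobenzoate F9. Methanolysis (K2CO3, MeOH, 0 °C) gives the silyl ether of the target F10, and HF·pyridine returns to 28.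

**Further compounds**

F1 | step 13 | C10 methyl carbinol from 14 (C10 epimers): (2S,3S,6S)-2-(ArCH2)-3-[(tert-butyldimethylsilyl)oxy]-1-methyl-6-(prop-1-en-2-yl)cyclohexan-1-ol | CC1(O)[C@H](C(C)=C)CC[C@H](O[Si](C)(C)C(C)(C)C)[C@@H]1Cc1cc(OC)c(Br)cc1OCOC
F2 | step 13 | methyl oxalate of F1 | COC(=O)C(=O)OC1(C)[C@H](C(C)=C)CC[C@H](O[Si](C)(C)C(C)(C)C)[C@@H]1Cc1cc(OC)c(Br)cc1OCOC
F3 | step 13 | cesium oxalate of F1 | [Cs+].[O-]C(=O)C(=O)OC1(C)[C@H](C(C)=C)CC[C@H](O[Si](C)(C)C(C)(C)C)[C@@H]1Cc1cc(OC)c(Br)cc1OCOC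
F4 | step 13 | C10-allylated vinyl sulfone: tert-butyl{[2-(ArCH2)-3-methyl-3-[2-(phenylsulfonyl)prop-2-en-1-yl]-4-(prop-1-en-2-yl)cyclohexyl]oxy}dimethylsilane, C10 methyl cis to the C5 and C9 substituents | C=C(C[C@@]1(C)[C@H](C(C)=C)CC[C@H](O[Si](C)(C)C(C)(C)C)[C@@H]1Cc1cc(OC)c(Br)cc1OCOC)S(=O)(=O)c1ccccc1
F5 | step 21 | (2S,4S)-pentane-2,4-diyl ketal analogue of 25 | C=C1CC[C@H]2C(C)(C)CCC[C@]2(C)[C@H]1CC1=CC2(O[C@@H](C)C[C@H](C)O2)C(CO)=CC1=O
F6 | step 21 | (2S,4S)-pentane-2,4-diyl ketal analogue of 26 | C=C1CC[C@H]2C(C)(C)CCC[C@]2(C)[C@H]1C[C@]12O[C@H]1C1(O[C@@H](C)C[C@H](C)O1)C(CO)=CC2=O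
F7 | step 23 | (1S,5S,6S) epimer of 28 (cis epoxy alcohol) | C=C1CC[C@H]2C(C)(C)CCC[C@]2(C)[C@H]1C[C@]12O[C@H]1[C@@H](O)C(CO)=CC2=O
F8 | step 23 | primary tert-butyldimethylsilyl ether of F7 | C=C1CC[C@H]2C(C)(C)CCC[C@]2(C)[C@H]1C[C@]12O[C@H]1[C@@H](O)C(CO[Si](C)(C)C(C)(C)C)=CC2=O
F9 | step 23 | 4-nitrobenzoate of the C5′-inverted alcohol with the primary silyl ether | C=C1CC[C@H]2C(C)(C)CCC[C@]2(C)[C@H]1C[C@]12O[C@H]1[C@H](OC(=O)c3ccc(cc3)[N+](=O)[O-])C(CO[Si](C)(C)C(C)(C)C)=CC2=O
F10 | step 23 | primary tert-butyldimethylsilyl ether of 28 | C=C1CC[C@H]2C(C)(C)CCC[C@]2(C)[C@H]1C[C@]12O[C@H]1[C@H](O)C(CO[Si](C)(C)C(C)(C)C)=CC2=O
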